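**Strategy.** Ring B (C1′–C6′; C1′ bonded to benzofuran C2) carries oxygen at C3′ and C5′, both meta to C1′, so it is the aromatised form of a symmetrical 5-(benzofuran-2-yl)cyclohexane-1,3-dione. Cutting C1′–C6′ and C4′–C5′ leads back to dimethyl malonate and an (E)-4-(benzofuran-2-yl)but-3-en-2-one that already holds the finished A-ring/furan unit (C5–OMOM, C6–OMe, C7–prenyl). A single Michael–Claisen annulation makes both bonds and closes the six-membered ring with the two oxygens in place; the symmetry of the decarboxylated dione then makes mono-O-methylation unambiguous and dehydrogenation delivers the 3-methoxy-5-arylphenol. The enone is built from vanillin.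

Key step: step 9

Assumption: the target has no stereogenic element, so the structure as drawn is its only stereoisomer; stereocentres that appear in intermediates (THP acetal carbon in 5, 7, 8; ring carbons in 20–22 and 24–26; sulfur in 26) form without control and are all removed before the target.

Abbreviation: Bf = 6-methoxy-5-(methoxymethoxy)-7-(3-methylbut-2-en-1-yl)-1-benzofuran-2-yl.

**Step 1**
Reactants: 1 vanillin
Product: 2 3-methoxy-4-(methoxymethoxy)benzaldehyde
Conditions: MOMCl, iPr2NEt, CH2Cl2, 0 °C → rt
Reagents that add atoms: chloromethyl methyl ether, COCCl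
Why: O-alkylation of the phenoxide (MOM protection) gives an acetal ether that should tolerate the later peracid, organolithium, hydride and alkoxide steps and can be removed last by mild acid.

**Step 2**
Reactants: 2 3-methoxy-4-(methoxymethoxy)benzaldehyde
Product: 4 3-methoxy-4-(methoxymethoxy)phenol, via aryl formate 3 (not isolated)
Conditions: mCPBA, CH2Cl2, 0 °C → rt; then K2CO3 (cat.), MeOH, rt
Reagents that add atoms: mCPBA, O=C(OO)c1cccc(Cl)c1
Why: Dakin-type Baeyer–Villiger oxidation in which the electron-rich p-alkoxyaryl group migrates to give the formate, followed by base-catalysed transesterification to the phenol; the peracid is used before any alkene is present.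

**Step 3**
Reactants: 4 3-methoxy-4-(methoxymethoxy)phenol
Product: 5 2-[3-methoxy-4-(methoxymethoxy)phenoxy]tetrahydro-2H-pyran (racemic)
Conditions: 3,4-dihydro-2H-pyran, PPTS (cat.), CH2Cl2, rt
Reagents that add atoms: 3,4-dihydro-2H-pyran, C1=COCCC1
Why: Acid-catalysed addition of the phenol to the enol ether (THP protection) installs an oxygen directing group that is clearly more acid-labile than the aryl MOM ether.

**Step 4**
Reactants: 5 2-[3-methoxy-4-(methoxymethoxy)phenoxy]tetrahydro-2H-pyran; 6 prenyl bromide
Product: 9 3-methoxy-4-(methoxymethoxy)-2-(3-methylbut-2-en-1-yl)phenol, via aryllithium 7 (not isolated), via prenylated THP ether 8 (not isolated)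
Conditions: n-BuLi, TMEDA, THF, 0 °C; CuBr·SMe2 (10 mol %), prenyl bromide, −78 °C → rt; crude, PPTS (cat.), MeOH, rt
Reagents that add atoms: none
Why: Directed ortho-metalation at the carbon flanked by OTHP and OMe (cooperative 1,3-directing groups, as in the C3 lithiation of 1,2,4-trialkoxybenzenes), copper-catalysed SN2 allylation, then methanolysis of the THP acetal, which should ionise far faster than the MOM ether under PPTS.

**Step 5**
Reactants: 9 3-methoxy-4-(methoxymethoxy)-2-(3-methylbut-2-en-1-yl)phenol; 10 paraformaldehyde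
Product: 11 2-hydroxy-4-methoxy-5-(methoxymethoxy)-3-(3-methylbut-2-en-1-yl)benzaldehyde
Conditions: MgCl2, Et3N, MeCN, reflux
Reagents that add atoms: none
Why: Magnesium-mediated ortho-formylation (Casnati–Skattebøl): the magnesium phenoxide delivers formaldehyde to the only free ortho carbon (the other ortho carbon bears prenyl, the para carbon OMOM) and a second formaldehyde oxidises the benzylic alkoxide to the aldehyde by hydride transfer.

**Step 6**
Reactants: 11 2-hydroxy-4-methoxy-5-(methoxymethoxy)-3-(3-methylbut-2-en-1-yl)benzaldehyde; 12 ethyl bromoacetate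
Product: 14 ethyl Bf-carboxylate [ethyl 6-methoxy-5-(methoxymethoxy)-7-(3-methylbut-2-en-1-yl)-1-benzofuran-2-carboxylate], via aryloxyacetate 13 (not isolated)
Conditions: K2CO3, DMF, rt → 100 °C
Reagents that add atoms: none
Why: Rap–Stoermer-type benzofuran synthesis in which O-alkylation is followed by intramolecular aldol condensation of the ester enolate onto the aldehyde, with dehydration driven by formation of the aromatic furan.

**Step 7**
Reactants: 14 ethyl Bf-carboxylate
Product: 15 Bf-methanol
Conditions: LiAlH4, THF, 0 °C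
Reagents that add atoms: none
Why: Hydride reduction of the ester to the primary alcohol, to which the MOM acetal, aryl ethers, benzofuran and isolated alkene are inert.

**Step 8**
Reactants: 15 Bf-methanol; 16 1-(triphenylphosphoranylidene)propan-2-one
Product: 18 (E)-4-Bf-but-3-en-2-one, via benzofuran-2-carbaldehyde 17 (not isolated)
Conditions: activated MnO2, toluene, 80 °C
Reagents that add atoms: none
Why: Tandem MnO2 oxidation of the heteroaryl-benzylic alcohol and Wittig olefination with a stabilised ylide should give the E-enone directly, avoiding the double condensation possible in an aldol reaction with acetone.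

**Step 9**
Reactants: 18 (E)-4-Bf-but-3-en-2-one; 19 dimethyl malonate
Product: 21 methyl 6-Bf-2,4-dioxocyclohexane-1-carboxylate (racemic), via Michael adduct 20 (not isolated)
Conditions: NaOMe (1.3 equiv), MeOH, reflux; AcOH, 0 °C
Reagents that add atoms: none
Why: Sodium methoxide deprotonates dimethyl malonate and the soft carbanion adds reversibly to the β-carbon of enone 18, the carbon bearing Bf, forming C1′–C6′ (C6′ is the malonate CH); proton exchange then gives the terminal methyl-ketone enolate (C4′), which attacks one malonate ester carbonyl (C5′) and expels methoxide. This is the classical Michael–Claisen annulation that converts arylidene- and furfurylidene-acetones into 5-substituted cyclohexane-1,3-diones. The ring closes in a 6-(enolexo)-exo-trig mode. The two ring stereocentres of 21 (C1 and C6) arise racemic and need no control, since C1 is lost on decarboxylation and C6 becomes non-stereogenic in 23 and sp2 on aromatisation. The step needs conjugate rather than carbonyl addition and closure from the methyl-side enolate: the stabilised malonate anion adds 1,2 only reversibly, the internal enolate could form only a four-membered ring, and deprotonation of the acidic β-dicarbonyl product pulls all preceding equilibria forward.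

**Step 10**
Reactants: 21 methyl 6-Bf-2,4-dioxocyclohexane-1-carboxylate
Product: 23 5-Bf-cyclohexane-1,3-dione, via keto acid 22 (not isolated)
Conditions: NaOH, H2O/MeOH, reflux; then 1 M HCl to pH 3–4, 60 °C
Reagents that add atoms: none
Why: Saponification followed by decarboxylation of the β-keto acid through its cyclic six-membered transition state; the dione enolate resists retro-Claisen cleavage in base and pH 3–4 should be too mild to cleave the aryl MOM ether.

**Step 11**
Reactants: 23 5-Bf-cyclohexane-1,3-dione
Product: 24 3-methoxy-5-Bf-cyclohex-2-en-1-one (racemic)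
Conditions: TMSCHN2, MeOH/toluene, 0 °C → rt
Reagents that add atoms: (trimethylsilyl)diazomethane, C[Si](C)(C)C=[N+]=[N-]
Why: O-methylation of the acidic enolised 1,3-dione by the diazoalkane; the two carbonyls are equivalent, so only one vinylogous ester can form, and no acid is present to threaten the MOM group.

**Step 12**
Reactants: 24 3-methoxy-5-Bf-cyclohex-2-en-1-one
Product: 28 3-methoxy-5-Bf-phenol, via lithium dienolate 25 (not isolated), via sulfilimine adduct 26 (not isolated), via dienone 27 (not isolated)
Conditions: LDA, THF, −78 °C; PhS(Cl)=NtBu, −78 → 0 °C; aq NH4Cl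
Reagents that add atoms: none
Why: Mukaiyama dehydrogenation: the kinetic α′-enolate of the vinylogous ester attacks sulfur, the α-sulfilimine undergoes syn-elimination of the C5–H through a five-membered transition state, and the cross-conjugated dienone tautomerises to the phenol, with no oxidant present that could attack the prenyl alkene or the electron-rich arenes.

**Step 13**
Reactants: 28 3-methoxy-5-Bf-phenol
Product: 29 dinklagein A
Conditions: 2 M aq HCl, MeOH, 40 °C
Reagents that add atoms: none
Why: Acid-catalysed methanolysis of the MOM acetal; the prenyl group sits between OMe and the furan oxygen, so no free ortho-hydroxyl is available for chroman formation.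

**Compound list**
1 | vanillin (4-hydroxy-3-methoxybenzaldehyde) | COc1cc(C=O)ccc1O | starting material
2 | 3-methoxy-4-(methoxymethoxy)benzaldehyde | COCOc1ccc(C=O)cc1OC | intermediate
3 | 3-methoxy-4-(methoxymethoxy)phenyl formate | COCOc1ccc(OC=O)cc1OC | intermediate (not isolated)
4 | 3-methoxy-4-(methoxymethoxy)phenol | COCOc1ccc(O)cc1OC | intermediate
5 | 2-[3-methoxy-4-(methoxymethoxy)phenoxy]tetrahydro-2H-pyran (racemic) | COCOc1ccc(OC2CCCCO2)cc1OC | intermediate
6 | prenyl bromide (1-bromo-3-methylbut-2-ene) | CC(C)=CCBr | starting material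
7 | {2-methoxy-3-(methoxymethoxy)-6-[(tetrahydro-2H-pyran-2-yl)oxy]phenyl}lithium (racemic) | [Li]c1c(OC2CCCCO2)ccc(OCOC)c1OC | intermediate (not isolated)
8 | 2-[3-methoxy-4-(methoxymethoxy)-2-(3-methylbut-2-en-1-yl)phenoxy]tetrahydro-2H-pyran (racemic) | COCOc1ccc(OC2CCCCO2)c(CC=C(C)C)c1OC | intermediate (not isolated)
9 | 3-methoxy-4-(methoxymethoxy)-2-(3-methylbut-2-en-1-yl)phenol | COCOc1ccc(O)c(CC=C(C)C)c1OC | intermediate
10 | paraformaldehyde (written as formaldehyde) | C=O | starting material
11 | 2-hydroxy-4-methoxy-5-(methoxymethoxy)-3-(3-methylbut-2-en-1-yl)benzaldehyde | COCOc1cc(C=O)c(O)c(CC=C(C)C)c1OC | intermediate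
12 | ethyl bromoacetate | CCOC(=O)CBr | starting material
13 | ethyl 2-[2-formyl-5-methoxy-4-(methoxymethoxy)-6-(3-methylbut-2-en-1-yl)phenoxy]acetate | CCOC(=O)COc1c(C=O)cc(OCOC)c(OC)c1CC=C(C)C | intermediate (not isolated)
14 | ethyl 6-methoxy-5-(methoxymethoxy)-7-(3-methylbut-2-en-1-yl)-1-benzofuran-2-carboxylate | CCOC(=O)c1cc2cc(OCOC)c(OC)c(CC=C(C)C)c2o1 | intermediate
15 | [6-methoxy-5-(methoxymethoxy)-7-(3-methylbut-2-en-1-yl)-1-benzofuran-2-yl]methanol | OCc1cc2cc(OCOC)c(OC)c(CC=C(C)C)c2o1 | intermediate
16 | 1-(triphenylphosphoranylidene)propan-2-one | CC(=O)C=P(c1ccccc1)(c1ccccc1)c1ccccc1 | starting material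
17 | 6-methoxy-5-(methoxymethoxy)-7-(3-methylbut-2-en-1-yl)-1-benzofuran-2-carbaldehyde | O=Cc1cc2cc(OCOC)c(OC)c(CC=C(C)C)c2o1 | intermediate (not isolated)
18 | (E)-4-[6-methoxy-5-(methoxymethoxy)-7-(3-methylbut-2-en-1-yl)-1-benzofuran-2-yl]but-3-en-2-one | CC(=O)/C=C/c1cc2cc(OCOC)c(OC)c(CC=C(C)C)c2o1 | intermediate
19 | dimethyl malonate | COC(=O)CC(=O)OC | starting material
20 | dimethyl 2-{1-[6-methoxy-5-(methoxymethoxy)-7-(3-methylbut-2-en-1-yl)-1-benzofuran-2-yl]-3-oxobutyl}malonate (racemic) | COC(=O)C(C(=O)OC)C(CC(C)=O)c1cc2cc(OCOC)c(OC)c(CC=C(C)C)c2o1 | intermediate (not isolated)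
21 | methyl 6-[6-methoxy-5-(methoxymethoxy)-7-(3-methylbut-2-en-1-yl)-1-benzofuran-2-yl]-2,4-dioxocyclohexane-1-carboxylate (racemic; relative configuration not controlled; largely enolised) | COC(=O)C1C(=O)CC(=O)CC1c1cc2cc(OCOC)c(OC)c(CC=C(C)C)c2o1 | intermediate
22 | 6-[6-methoxy-5-(methoxymethoxy)-7-(3-methylbut-2-en-1-yl)-1-benzofuran-2-yl]-2,4-dioxocyclohexane-1-carboxylic acid (racemic) | OC(=O)C1C(=O)CC(=O)CC1c1cc2cc(OCOC)c(OC)c(CC=C(C)C)c2o1 | intermediate (not isolated)
23 | 5-[6-methoxy-5-(methoxymethoxy)-7-(3-methylbut-2-en-1-yl)-1-benzofuran-2-yl]cyclohexane-1,3-dione | O=C1CC(=O)CC(c2cc3cc(OCOC)c(OC)c(CC=C(C)C)c3o2)C1 | intermediate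
24 | 3-methoxy-5-[6-methoxy-5-(methoxymethoxy)-7-(3-methylbut-2-en-1-yl)-1-benzofuran-2-yl]cyclohex-2-en-1-one (racemic) | COC1=CC(=O)CC(c2cc3cc(OCOC)c(OC)c(CC=C(C)C)c3o2)C1 | intermediate
25 | lithium 5-methoxy-3-[6-methoxy-5-(methoxymethoxy)-7-(3-methylbut-2-en-1-yl)-1-benzofuran-2-yl]cyclohexa-1,5-dien-1-olate (racemic) | [Li]OC1=CC(c2cc3cc(OCOC)c(OC)c(CC=C(C)C)c3o2)CC(OC)=C1 | intermediate (not isolated)
26 | 6-(N-tert-butyl-S-phenylsulfinimidoyl)-3-methoxy-5-[6-methoxy-5-(methoxymethoxy)-7-(3-methylbut-2-en-1-yl)-1-benzofuran-2-yl]cyclohex-2-en-1-one (mixture of stereoisomers) | COC1=CC(=O)C(S(=NC(C)(C)C)c2ccccc2)C(c2cc3cc(OCOC)c(OC)c(CC=C(C)C)c3o2)C1 | intermediate (not isolated)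
27 | 3-methoxy-5-[6-methoxy-5-(methoxymethoxy)-7-(3-methylbut-2-en-1-yl)-1-benzofuran-2-yl]cyclohexa-2,5-dien-1-one | COC1=CC(=O)C=C(c2cc3cc(OCOC)c(OC)c(CC=C(C)C)c3o2)C1 | intermediate (not isolated)
28 | 3-methoxy-5-[6-methoxy-5-(methoxymethoxy)-7-(3-methylbut-2-en-1-yl)-1-benzofuran-2-yl]phenol | COCOc1cc2cc(-c3cc(O)cc(OC)c3)oc2c(CC=C(C)C)c1OC | intermediate
29 | dinklagein A, 2-(3-hydroxy-5-methoxyphenyl)-6-methoxy-7-(3-methylbut-2-en-1-yl)-1-benzofuran-5-ol | COc1cc(O)cc(-c2cc3cc(O)c(OC)c(CC=C(C)C)c3o2)c1 | target

**Total step count:** 13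
**Longest linear sequence:** 13 steps (vanillin to the target; all other inputs are purchased)

**Steps most likely to fail**

Step 9. The conjugate addition may stall or reverse, because the donor benzofuran lowers the electrophilicity of the enone. The base-sensitive methyl enone may also be consumed by self-condensation before ring closure. The fallback reverses the polarity of the partners so that the acceptor has no enolisable position. It sets out from alcohol 15. Tandem MnO2 oxidation–Wittig reaction with ethyl (triphenylphosphoranylidene)acetate should give ethyl (2E)-3-[6-methoxy-5-(methoxymethoxy)-7-(3-methylbut-2-en-1-yl)-1-benzofuran-2-yl]prop-2-enoate F4. Ethyl acetoacetate with NaOEt in refluxing EtOH should add in Michael fashion to give diethyl 2-acetyl-3-[6-methoxy-5-(methoxymethoxy)-7-(3-methylbut-2-en-1-yl)-1-benzofuran-2-yl]pentanedioate F5. Its methyl-ketone enolate closes onto the other ester in the same pot to give ethyl 6-[6-methoxy-5-(methoxymethoxy)-7-(3-methylbut-2-en-1-yl)-1-benzofuran-2-yl]-2,4-dioxocyclohexane-1-carboxylate F6. Saponification and decarboxylation under the conditions of step 10 pass through acid 22 and come back to the route at dione 23.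

Step 12. Proton transfer between unreacted enolate and the newly formed acidic intermediates may stop the dehydrogenation short, or the sulfur electrophile may be captured without elimination. The fallback is a Saegusa–Ito oxidation and sets out from 24. LDA and TMSCl at −78 °C should trap the same α′-enolate 25 as the silyl dienol ether {[5-methoxy-3-(6-methoxy-5-(methoxymethoxy)-7-(3-methylbut-2-en-1-yl)-1-benzofuran-2-yl)cyclohexa-1,5-dien-1-yl]oxy}trimethylsilane F7. Pd(OAc)2 in MeCN at rt then effects β-hydride elimination from the palladium enolate to give dienone 27, which tautomerises, so the fallback comes back at 28.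

Step 4. Regiocontrol in the lithiation may be lost through competing metalation next to OMOM, the allylation may suffer allylic transposition, or the MOM group may be partly lost during THP methanolysis. The fallback uses a non-acetal directing group and sets out from phenol 4. ClCONEt2 with K2CO3 in MeCN should give 3-methoxy-4-(methoxymethoxy)phenyl N,N-diethylcarbamate F1. s-BuLi/TMEDA at −78 °C metalates between the carbamate and OMe to give {6-[(diethylcarbamoyl)oxy]-2-methoxy-3-(methoxymethoxy)phenyl}lithium F2. Prenyl bromide with catalytic CuBr·SMe2 at −78 °C, below the temperature of the anionic Fries rearrangement, gives 3-methoxy-4-(methoxymethoxy)-2-(3-methylbut-2-en-1-yl)phenyl N,N-diethylcarbamate F3. LiAlH4 in THF cleaves the carbamate reductively under conditions that cannot touch the MOM ether, and the fallback comes back at 9.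

**Further compounds**
F1 | step 4 | 3-methoxy-4-(methoxymethoxy)phenyl N,N-diethylcarbamate | CCN(CC)C(=O)Oc1ccc(OCOC)c(OC)c1
F2 | step 4 | {6-[(diethylcarbamoyl)oxy]-2-methoxy-3-(methoxymethoxy)phenyl}lithium | [Li]c1c(OC(=O)N(CC)CC)ccc(OCOC)c1OC
F3 | step 4 | 3-methoxy-4-(methoxymethoxy)-2-(3-methylbut-2-en-1-yl)phenyl N,N-diethylcarbamate | CCN(CC)C(=O)Oc1ccc(OCOC)c(OC)c1CC=C(C)C
F4 | step 9 | ethyl (2E)-3-[6-methoxy-5-(methoxymethoxy)-7-(3-methylbut-2-en-1-yl)-1-benzofuran-2-yl]prop-2-enoate | CCOC(=O)/C=C/c1cc2cc(OCOC)c(OC)c(CC=C(C)C)c2o1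
F5 | step 9 | diethyl 2-acetyl-3-[6-methoxy-5-(methoxymethoxy)-7-(3-methylbut-2-en-1-yl)-1-benzofuran-2-yl]pentanedioate (mixture of stereoisomers) | CCOC(=O)CC(c1cc2cc(OCOC)c(OC)c(CC=C(C)C)c2o1)C(C(C)=O)C(=O)OCC
F6 | step 9 | ethyl 6-[6-methoxy-5-(methoxymethoxy)-7-(3-methylbut-2-en-1-yl)-1-benzofuran-2-yl]-2,4-dioxocyclohexane-1-carboxylate (racemic) | CCOC(=O)C1C(=O)CC(=O)CC1c1cc2cc(OCOC)c(OC)c(CC=C(C)C)c2o1
F7 | step 12 | {[5-methoxy-3-(6-methoxy-5-(methoxymethoxy)-7-(3-methylbut-2-en-1-yl)-1-benzofuran-2-yl)cyclohexa-1,5-dien-1-yl]oxy}trimethylsilane (racemic) | C[Si](C)(C)OC1=CC(c2cc3cc(OCOC)c(OC)c(CC=C(C)C)c3o2)CC(OC)=C1
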